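**Retrosynthetic overview**
1. Target 21 ⇐ tris-MOM ether 20; the three MOM groups are removed last.
2. 20 ⇐ seven-membered 2-aryl-1,3-benzodioxepin-5-one 19 by a catalytic asymmetric 1,2-O→C shift of the acetal carbon (ring contraction 7→6), which forms C2–C3, the pyranone ring and both stereocentres.
3. 19 ⇐ acetalisation of hydroxy ketone 11 (A ring with C3/C4) with MOM-vanillin 17 (B ring with C2).
4. 11 ⇐ resorcinol: MOM protection, C2 prenylation, C5 C–H borylation/oxidation (this oxygen becomes O1), ortho-formylation, hydroxymethylation. 17 ⇐ catechol: mono-methylation, para-formylation with glyoxylic acid, MOM protection.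
5. Ring order: both benzene rings are bought; the dioxepinone ring is made in step 9 and contracted to the chromanone ring in step 10.

Assumption: the SMILES is read as the 2,3-trans (2R,3R) dihydroflavonol; step 10 is written for the catalyst enantiomer that gives this isomer.

**Route**

Step 1
Reactants: 1 resorcinol
Product: 2 1,3-bis(methoxymethoxy)benzene
Conditions: NaH (2.5 equiv), MOMCl (2.4 equiv), DMF, 0 °C → rt
Reagents that add atoms: chloromethyl methyl ether (MOMCl), COCCl
Why: Williamson-type double O-alkylation (MOM protection) gives the two ethers that direct the next lithiation and later mask O5 and O7.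

Step 2
Reactants: 2 1,3-bis(methoxymethoxy)benzene; 3 prenyl bromide
Product: 5 1,3-bis(methoxymethoxy)-2-(3-methylbut-2-en-1-yl)benzene, via aryllithium 4 (not isolated)
Conditions: n-BuLi (1.1 equiv), THF, 0 °C → rt; CuI (10 mol%), then 3, −78 °C → rt
Reagents that add atoms: n-butyllithium, [Li]CCCC (lithium of intermediate 4 only)
Why: directed ortho-metalation between the two OMOM groups followed by SN2 alkylation with prenyl bromide places the prenyl group between the two protected oxygens.

Step 3
Reactants: 5 1,3-bis(methoxymethoxy)-2-(3-methylbut-2-en-1-yl)benzene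
Product: 7 3,5-bis(methoxymethoxy)-4-(3-methylbut-2-en-1-yl)phenol, via arylboronic pinacol ester 6 (not isolated)
Conditions: [Ir(OMe)(cod)]2 (1.5 mol%), dtbpy (3 mol%), B2pin2 (0.55 equiv), THF, 60 °C; then 30% H2O2, 2 M NaOH, THF, 0 °C
Reagents that add atoms: bis(pinacolato)diboron, CC1(C)OB(OC1(C)C)B1OC(C)(C)C(C)(C)O1 (boron and pinacolate of intermediate 6); hydrogen peroxide, OO (phenol oxygen of 7)
Why: sterically controlled Ir-catalysed C–H borylation occurs at the only C–H without an ortho substituent, and basic peroxide oxidation of the boronate (which leaves the trisubstituted alkene alone) gives the phenol.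

Step 4
Reactants: 7 3,5-bis(methoxymethoxy)-4-(3-methylbut-2-en-1-yl)phenol; 8 formaldehyde (used as paraformaldehyde)
Product: 10 6-hydroxy-2,4-bis(methoxymethoxy)-3-(3-methylbut-2-en-1-yl)benzaldehyde, via salicyl alcohol 9 (not isolated)
Conditions: MgCl2 (1.5 equiv), Et3N (3.75 equiv), (CH2O)n (6 equiv), MeCN, 80 °C
Reagents that add atoms: none
Why: magnesium-phenoxide-directed ortho-hydroxymethylation followed by Oppenauer-type hydride transfer to a second formaldehyde (ortho-specific formylation); the two ortho positions are equivalent, so one aldehyde forms.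

Step 5
Reactants: 10 6-hydroxy-2,4-bis(methoxymethoxy)-3-(3-methylbut-2-en-1-yl)benzaldehyde; 8 formaldehyde (used as paraformaldehyde)
Product: 11 2-hydroxy-1-[6-hydroxy-2,4-bis(methoxymethoxy)-3-(3-methylbut-2-en-1-yl)phenyl]ethan-1-one
Conditions: (CH2O)n (3 equiv), 3-benzyl-5-(2-hydroxyethyl)-4-methylthiazolium chloride (15 mol%), i-Pr2NEt (30 mol%), THF, 60 °C
Reagents that add atoms: none
Why: N-heterocyclic-carbene-catalysed cross-acyloin reaction (hydroxymethylation): the Breslow intermediate of the aryl aldehyde adds to formaldehyde to give the hydroxymethyl ketone.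

Step 6
Reactants: 12 catechol
Product: 13 guaiacol (2-methoxyphenol)
Conditions: MeI (1.0 equiv), K2CO3 (1.0 equiv), acetone, reflux; guaiacol separated from veratrole and catechol by extraction and distillation
Reagents that add atoms: iodomethane, CI
Why: Williamson mono-O-methylation with one equivalent of electrophile.

Step 7
Reactants: 13 guaiacol (2-methoxyphenol); 14 glyoxylic acid
Product: 16 vanillin (4-hydroxy-3-methoxybenzaldehyde), via mandelic acid 15 (not isolated)
Conditions: 14 (50% aq.), NaOH, H2O, rt; then CuSO4 (5 mol%), O2 (1 atm), aq. NaOH, 95 °C; H2SO4 work-up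
Reagents that add atoms: none
Why: the phenoxide undergoes para-selective electrophilic hydroxyalkylation by glyoxylate, and Cu-catalysed aerobic oxidative decarboxylation of the mandelate gives the aldehyde.

Step 8
Reactants: 16 vanillin (4-hydroxy-3-methoxybenzaldehyde)
Product: 17 3-methoxy-4-(methoxymethoxy)benzaldehyde
Conditions: MOMCl (1.3 equiv), K2CO3 (2 equiv), acetone, rt
Reagents that add atoms: chloromethyl methyl ether (MOMCl), COCCl
Why: phenol O-alkylation (MOM protection) prevents quinone-methide formation at the acetal stage and after.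

Step 9
Reactants: 11 2-hydroxy-1-[6-hydroxy-2,4-bis(methoxymethoxy)-3-(3-methylbut-2-en-1-yl)phenyl]ethan-1-one; 17 3-methoxy-4-(methoxymethoxy)benzaldehyde
Product: 19 rac-2-[3-methoxy-4-(methoxymethoxy)phenyl]-6,8-bis(methoxymethoxy)-7-(3-methylbut-2-en-1-yl)-2H-1,3-benzodioxepin-5(4H)-one, via dimethyl acetal 18 (not isolated)
Conditions: 17, HC(OMe)3 (3 equiv), PPTS (5 mol%), MeOH, 40 °C, evaporate; then 11, PPTS (10 mol%), PhMe, 5 Å MS, 50 °C
Reagents that add atoms: trimethyl orthoformate, COC(OC)OC (the two methoxy groups of intermediate 18; none of its atoms remain in 19)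
Why: transacetalisation, first by the primary OH and then by the phenol OH, is driven by methanol removal and closes the seven-membered cyclic acetal; PPTS should be too weak to trigger the rearrangement of step 10, and only the unprotected phenol oxygen (the future O1) can take part.

Step 10
Reactants: 19 rac-2-[3-methoxy-4-(methoxymethoxy)phenyl]-6,8-bis(methoxymethoxy)-7-(3-methylbut-2-en-1-yl)-2H-1,3-benzodioxepin-5(4H)-one
Product: 20 (2R,3R)-3-hydroxy-2-[3-methoxy-4-(methoxymethoxy)phenyl]-5,7-bis(methoxymethoxy)-6-(3-methylbut-2-en-1-yl)-2,3-dihydro-4H-chromen-4-one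
Conditions: 3,3′-bis(2,4,6-triisopropylphenyl)-BINOL N-triflylphosphoramide (10 mol%; enantiomer chosen for the configuration of 20), 5 Å MS, PhMe (0.02 M), 0 °C → rt
Reagents that add atoms: none
Why: Proposed new method: a catalytic enantioselective 1,2-O→C acetal shift with ring contraction (7→6), in which the chiral acid protonates O3, C2–O3 heterolysis gives an aryloxy-substituted 4-alkoxybenzyl oxocarbenium ion paired with the chiral phosphoramidate, the released α-hydroxy ketone arm enolises to the enediol inside the ion pair, and its C3 adds to C2 in a 6-endo aldol/Prins-type closure, so that C2 has moved from O3 to C3; C–C bond formation is the only irreversible event (the racemic acetal centre is erased on ionisation), the chiral anion selects the C3 face (3R), and the chair-like closure with equatorial aryl, backed by reversible O1–C2 ionisation that leaves C3 untouched, gives the 2,3-trans (2R) isomer; the closest known reaction types are the Petasis–Ferrier rearrangement and its chiral-phosphoric-acid-catalysed aza variant (1,3-O→C shifts of enol acetals and aminals) and the anionic acetal [1,2]-Wittig rearrangement.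

Step 11
Reactants: 20 (2R,3R)-3-hydroxy-2-[3-methoxy-4-(methoxymethoxy)phenyl]-5,7-bis(methoxymethoxy)-6-(3-methylbut-2-en-1-yl)-2,3-dihydro-4H-chromen-4-one
Product: 21 (2R,3R)-3,5,7-trihydroxy-2-(4-hydroxy-3-methoxyphenyl)-6-(3-methylbut-2-en-1-yl)-2,3-dihydro-4H-chromen-4-one
Conditions: 3 M aq. HCl/MeOH (1:4), 40 °C
Reagents that add atoms: none
Why: acid-catalysed acetal exchange with methanol removes the three MOM groups under conditions mild enough to spare the prenyl group, and neither stereocentre is affected (the trans isomer is also the thermodynamic one).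

**Compound list**
1 | resorcinol (benzene-1,3-diol) | Oc1cccc(O)c1 | starting material
2 | 1,3-bis(methoxymethoxy)benzene | COCOc1cccc(OCOC)c1 | intermediate
3 | prenyl bromide (1-bromo-3-methylbut-2-ene) | CC(C)=CCBr | starting material
4 | [2,6-bis(methoxymethoxy)phenyl]lithium | [Li]c1c(OCOC)cccc1OCOC | intermediate (not isolated)
5 | 1,3-bis(methoxymethoxy)-2-(3-methylbut-2-en-1-yl)benzene | COCOc1cccc(OCOC)c1CC=C(C)C | intermediate
6 | 2-[3,5-bis(methoxymethoxy)-4-(3-methylbut-2-en-1-yl)phenyl]-4,4,5,5-tetramethyl-1,3,2-dioxaborolane | COCOc1cc(B2OC(C)(C)C(C)(C)O2)cc(OCOC)c1CC=C(C)C | intermediate (not isolated)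
7 | 3,5-bis(methoxymethoxy)-4-(3-methylbut-2-en-1-yl)phenol | COCOc1cc(O)cc(OCOC)c1CC=C(C)C | intermediate
8 | formaldehyde (used as paraformaldehyde) | C=O | starting material
9 | 2-(hydroxymethyl)-3,5-bis(methoxymethoxy)-4-(3-methylbut-2-en-1-yl)phenol (as its magnesium salt) | OCc1c(O)cc(OCOC)c(CC=C(C)C)c1OCOC | intermediate (not isolated)
10 | 6-hydroxy-2,4-bis(methoxymethoxy)-3-(3-methylbut-2-en-1-yl)benzaldehyde | O=Cc1c(O)cc(OCOC)c(CC=C(C)C)c1OCOC | intermediate
11 | 2-hydroxy-1-[6-hydroxy-2,4-bis(methoxymethoxy)-3-(3-methylbut-2-en-1-yl)phenyl]ethan-1-one | O=C(CO)c1c(O)cc(OCOC)c(CC=C(C)C)c1OCOC | intermediate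
12 | catechol (benzene-1,2-diol) | Oc1ccccc1O | starting material
13 | guaiacol (2-methoxyphenol) | COc1ccccc1O | intermediate
14 | glyoxylic acid | O=CC(=O)O | starting material
15 | rac-4-hydroxy-3-methoxymandelic acid | COc1cc(C(O)C(=O)O)ccc1O | intermediate (not isolated)
16 | vanillin (4-hydroxy-3-methoxybenzaldehyde) | COc1cc(C=O)ccc1O | intermediate
17 | 3-methoxy-4-(methoxymethoxy)benzaldehyde | COCOc1ccc(C=O)cc1OC | intermediate
18 | 4-(dimethoxymethyl)-2-methoxy-1-(methoxymethoxy)benzene | COCOc1ccc(C(OC)OC)cc1OC | intermediate (not isolated)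
19 | rac-2-[3-methoxy-4-(methoxymethoxy)phenyl]-6,8-bis(methoxymethoxy)-7-(3-methylbut-2-en-1-yl)-2H-1,3-benzodioxepin-5(4H)-one (seven-membered cyclic acetal; O1 phenolic, O3 from the CH2OH) | COCOc1ccc(C2OCC(=O)c3c(OCOC)c(CC=C(C)C)c(OCOC)cc3O2)cc1OC | intermediate
20 | (2R,3R)-3-hydroxy-2-[3-methoxy-4-(methoxymethoxy)phenyl]-5,7-bis(methoxymethoxy)-6-(3-methylbut-2-en-1-yl)-2,3-dihydro-4H-chromen-4-one | COCOc1ccc([C@H]2Oc3cc(OCOC)c(CC=C(C)C)c(OCOC)c3C(=O)[C@@H]2O)cc1OC | intermediate
21 | (2R,3R)-3,5,7-trihydroxy-2-(4-hydroxy-3-methoxyphenyl)-6-(3-methylbut-2-en-1-yl)-2,3-dihydro-4H-chromen-4-one | COc1cc([C@H]2Oc3cc(O)c(CC=C(C)C)c(O)c3C(=O)[C@@H]2O)ccc1O | target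

**Step count and risks**

Total: 11 steps. Longest linear sequence: 8 steps (1, 2, 3, 4, 5, 9, 10, 11).

Most likely to fail:

Step 10 (the new ring contraction). It may stop at reversible ionisation without C–C bond formation, or give low ee through a racemic background path. The fallback uses known chemistry, sets out from 11 (with 17) and comes back at 20. A syn-selective direct catalytic asymmetric aldol reaction of the α-hydroxy ketone 11 with aldehyde 17 (Et2Zn/ProPhenol dinuclear zinc catalyst of the required handedness, THF, 4 Å MS, −35 °C) gives (2R,3S)-2,3-dihydroxy-1-[6-hydroxy-2,4-bis(methoxymethoxy)-3-(3-methylbut-2-en-1-yl)phenyl]-3-[3-methoxy-4-(methoxymethoxy)phenyl]propan-1-one F1. Mitsunobu cyclisation (PPh3, DIAD, THF, 0 °C) then lets the phenol oxygen displace the activated benzylic hydroxyl with inversion (S → R), closing the pyranone to the 2,3-trans product 20.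

Step 5 (hydroxymethylation). The di-ortho-substituted, phenoxide-bearing aldehyde may be slow to form the Breslow intermediate. The fallback sets out from 10 and comes back at 11. Addition of (isopropoxydimethylsilyl)methylmagnesium chloride (2.5 equiv, THF, 0 °C) to aldehyde 10 gives 1-[6-hydroxy-2,4-bis(methoxymethoxy)-3-(3-methylbut-2-en-1-yl)phenyl]-2-[dimethyl(propan-2-yloxy)silyl]ethan-1-ol F2. Tamao oxidation (30% H2O2, KF, KHCO3, THF/MeOH, rt) converts it into 1-[6-hydroxy-2,4-bis(methoxymethoxy)-3-(3-methylbut-2-en-1-yl)phenyl]ethane-1,2-diol F3, and selective oxidation of the benzylic alcohol (MnO2, CH2Cl2, rt) gives 11.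

Step 9 (seven-membered aryl alkyl acetal). The carbonyl-chelated phenol is a poor acetalisation partner and medium-ring closure competes with oligomeric acetals. The fallback sets out from 17 and 11 and comes back at 19. Reduction of 17 (NaBH4, MeOH, 0 °C) gives [3-methoxy-4-(methoxymethoxy)phenyl]methanol F4, which is converted (MsCl, Et3N, LiCl, THF, 0 °C) into 4-(chloromethyl)-2-methoxy-1-(methoxymethoxy)benzene F5. Williamson alkylation of the phenol of 11 (K2CO3, NaI cat., DMF, rt) gives 2-hydroxy-1-[6-{[3-methoxy-4-(methoxymethoxy)phenyl]methoxy}-2,4-bis(methoxymethoxy)-3-(3-methylbut-2-en-1-yl)phenyl]ethan-1-one F6. Oxidation of its electron-rich benzylic ether C–H (DDQ, 4 Å MS, CH2Cl2, 0 °C) generates the oxocarbenium ion, which the neighbouring primary hydroxyl traps to close the cyclic acetal 19.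

**Further compounds**
F1 | step 10 | (2R,3S)-2,3-dihydroxy-1-[6-hydroxy-2,4-bis(methoxymethoxy)-3-(3-methylbut-2-en-1-yl)phenyl]-3-[3-methoxy-4-(methoxymethoxy)phenyl]propan-1-one | O=C(c1c(O)cc(OCOC)c(CC=C(C)C)c1OCOC)[C@H](O)[C@@H](O)c1ccc(OCOC)c(OC)c1
F2 | step 5 | 1-[6-hydroxy-2,4-bis(methoxymethoxy)-3-(3-methylbut-2-en-1-yl)phenyl]-2-[dimethyl(propan-2-yloxy)silyl]ethan-1-ol | CC(C)O[Si](C)(C)CC(O)c1c(O)cc(OCOC)c(CC=C(C)C)c1OCOC
F3 | step 5 | 1-[6-hydroxy-2,4-bis(methoxymethoxy)-3-(3-methylbut-2-en-1-yl)phenyl]ethane-1,2-diol | OCC(O)c1c(O)cc(OCOC)c(CC=C(C)C)c1OCOC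
F4 | step 9 | [3-methoxy-4-(methoxymethoxy)phenyl]methanol | COCOc1ccc(CO)cc1OC
F5 | step 9 | 4-(chloromethyl)-2-methoxy-1-(methoxymethoxy)benzene | COCOc1ccc(CCl)cc1OC
F6 | step 9 | 2-hydroxy-1-[6-{[3-methoxy-4-(methoxymethoxy)phenyl]methoxy}-2,4-bis(methoxymethoxy)-3-(3-methylbut-2-en-1-yl)phenyl]ethan-1-one | OCC(=O)c1c(OCc2ccc(OCOC)c(OC)c2)cc(OCOC)c(CC=C(C)C)c1OCOC
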